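**Plan**
1. Cuts: the C3 angelate C–O bond, then C8=C17, C13=C14 and C11=C12 (olefinations), then both ring-B bonds C5–C10 and C8–C9 in a retro-Diels–Alder that opens rings A and B at once; the chain is cut at C4–C5 and C4–C19 (enolate alkylations) and at C1–C2 (acetoacetate γ-alkylation).
2. Enabling feature: ring B holds the methylene-bearing C8 next to the side-chain carbon C9 and opposite the fusion bond C5–C10. With oxygen on C8 and C11 as a formyl group it is the cyclohexene of a [4+2] between a C5=C6–C7=C8–O diene and the C9=C10 enal, with the ring-A carbons C1–C4 as tether.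
3. Forward: C11–C9=C10–C1 (allylic chloride) is joined to C2–C3–C4–C18 (acetoacetate); C19 and allyl (C5, C6) go onto C4; cross-metathesis adds C7 and C8; one cycloaddition closes rings A and B; C12–C16, C17 and the angelate follow.
4. Stereochemistry: C3 from Noyori hydrogenation; C4 from two chelate-controlled Fráter–Seebach alkylations (methyl, then allyl); C5, C9 and C10 from the formyl-endo cycloaddition on the tether chair locked by the trans-fused 3,18-acetonide; 13E from the Horner–Wadsworth–Emmons step; the Z ester from angelic acid.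

Key step: step 15

Assumption: labdane numbers are used for every intermediate (C18 = hydroxymethyl carbon on C4, C19 = methyl on C4, C20 = methyl on C10, C17 = exocyclic methylene carbon); the C8 configuration made in step 15 is immaterial because C8 becomes a ketone in step 20.

**Route**

Step 1
Reactants: 1 (2E)-4-chloro-3-methylbut-2-en-1-yl acetate
Product: 2 (2E)-4-chloro-3-methylbut-2-en-1-ol
Conditions: K2CO3 (0.1 equiv), MeOH, 0 °C
Reagents that add atoms: none
Why: Base-catalysed transesterification (methanolysis) should free the allylic alcohol, while the low methoxide concentration at 0 °C leaves the primary allylic chloride and the E alkene untouched.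

Step 2
Reactants: 2 (2E)-4-chloro-3-methylbut-2-en-1-ol
Product: 3 tert-butyl{[(2E)-4-chloro-3-methylbut-2-en-1-yl]oxy}diphenylsilane
Conditions: TBDPSCl, imidazole, CH2Cl2, 0 °C → rt
Reagents that add atoms: tert-butyl(chloro)diphenylsilane, CC(C)(C)[Si](Cl)(c1ccccc1)c1ccccc1
Why: Imidazole-promoted silylation of a primary alcohol; the TBDPS ether is chosen because it should survive the amide base, LiAlH4 and the warm methanolic hydrogenation that follow.

Step 3
Reactants: 4 methyl acetoacetate; 3 tert-butyl{[(2E)-4-chloro-3-methylbut-2-en-1-yl]oxy}diphenylsilane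
Product: 6 methyl (6E)-8-[(tert-butyldiphenylsilyl)oxy]-6-methyl-3-oxooct-6-enoate, via acetoacetate dianion 5 (not isolated)
Conditions: LiN(i-Pr)2 (LDA, 2.1 equiv), THF, 0 °C; then 3, 0 °C → rt
Reagents that add atoms: none
Why: γ-Alkylation of the acetoacetate dianion: the more basic terminal carbanion should displace the primary allylic chloride by SN2 without touching the E-trisubstituted alkene, joining C1 to C2.

Step 4
Reactants: 6 methyl (6E)-8-[(tert-butyldiphenylsilyl)oxy]-6-methyl-3-oxooct-6-enoate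
Product: 7 methyl (3R,6E)-8-[(tert-butyldiphenylsilyl)oxy]-3-hydroxy-6-methyloct-6-enoate
Conditions: H2 (4 atm), RuCl2[(R)-BINAP] (0.5 mol %), MeOH, 50 °C
Reagents that add atoms: none
Why: Noyori asymmetric hydrogenation of a β-keto ester: the (R)-BINAP–ruthenium catalyst should reduce the chelated keto ester to the 3R carbinol (C3), in the same sense as methyl acetoacetate gives methyl (R)-3-hydroxybutanoate, without reducing the trisubstituted allylic ether alkene.

Step 5
Reactants: 7 methyl (3R,6E)-8-[(tert-butyldiphenylsilyl)oxy]-3-hydroxy-6-methyloct-6-enoate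
Product: 9 methyl (2R,3R,6E)-8-[(tert-butyldiphenylsilyl)oxy]-3-hydroxy-2,6-dimethyloct-6-enoate, via chelated alkoxide–enolate dianion 8 (not isolated)
Conditions: LiN(i-Pr)2 (2.2 equiv), THF, −78 → −20 °C; MeI, −78 → 0 °C
Reagents that add atoms: iodomethane, CI
Why: Fráter–Seebach alkylation: the lithium-chelated alkoxide–enolate should be methylated on the face away from the C3 chain, giving the 2,3-anti ester and placing C19 on C4 (this centre is enolised again in step 6).

Step 6
Reactants: 9 methyl (2R,3R,6E)-8-[(tert-butyldiphenylsilyl)oxy]-3-hydroxy-2,6-dimethyloct-6-enoate; 10 allyl bromide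
Product: 12 methyl (2R,3R,6E)-8-[(tert-butyldiphenylsilyl)oxy]-3-hydroxy-2,6-dimethyl-2-(prop-2-en-1-yl)oct-6-enoate, via tetrasubstituted enolate dianion 11 (not isolated)
Conditions: LiN(i-Pr)2 (2.5 equiv), THF–DMPU, −78 → −10 °C; then 10, −78 → 0 °C
Reagents that add atoms: none
Why: Second Fráter–Seebach alkylation: the chelated tetrasubstituted enolate should again take the electrophile anti to the C3 chain, so the allyl group (C5, C6) ends up anti and the methyl group syn to O3, which sets the quaternary C4.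

Step 7
Reactants: 12 methyl (2R,3R,6E)-8-[(tert-butyldiphenylsilyl)oxy]-3-hydroxy-2,6-dimethyl-2-(prop-2-en-1-yl)oct-6-enoate
Product: 13 (2S,3R,6E)-8-[(tert-butyldiphenylsilyl)oxy]-2,6-dimethyl-2-(prop-2-en-1-yl)oct-6-ene-1,3-diol
Conditions: LiAlH4, THF, 0 °C → rt
Reagents that add atoms: none
Why: Hydride reduction of the ester should give the 1,3-diol (C18 hydroxymethyl), the neighbouring alkoxide assisting delivery to the hindered ester, with the silyl ether and both alkenes untouched.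

Step 8
Reactants: 13 (2S,3R,6E)-8-[(tert-butyldiphenylsilyl)oxy]-2,6-dimethyl-2-(prop-2-en-1-yl)oct-6-ene-1,3-diol
Product: 14 tert-butyl({(2E)-3-methyl-5-[(4R,5S)-2,2,5-trimethyl-5-(prop-2-en-1-yl)-1,3-dioxan-4-yl]pent-2-en-1-yl}oxy)diphenylsilane
Conditions: 2,2-dimethoxypropane, PPTS (cat.), CH2Cl2, rt
Reagents that add atoms: 2,2-dimethoxypropane, COC(C)(C)OC
Why: Acid-catalysed transacetalisation should tie O3 and O18 into the six-membered acetonide, which protects both and later locks the tether conformation.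

Step 9
Reactants: 14 tert-butyl({(2E)-3-methyl-5-[(4R,5S)-2,2,5-trimethyl-5-(prop-2-en-1-yl)-1,3-dioxan-4-yl]pent-2-en-1-yl}oxy)diphenylsilane
Product: 15 (2E)-3-methyl-5-[(4R,5S)-2,2,5-trimethyl-5-(prop-2-en-1-yl)-1,3-dioxan-4-yl]pent-2-en-1-ol
Conditions: Bu4NF, THF, 0 °C → rt
Reagents that add atoms: none
Why: Fluoride-induced desilylation should release the allylic C11 alcohol without affecting the acetonide.

Step 10
Reactants: 15 (2E)-3-methyl-5-[(4R,5S)-2,2,5-trimethyl-5-(prop-2-en-1-yl)-1,3-dioxan-4-yl]pent-2-en-1-ol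
Product: 16 (2E)-3-methyl-5-[(4R,5S)-2,2,5-trimethyl-5-(prop-2-en-1-yl)-1,3-dioxan-4-yl]pent-2-en-1-yl acetate
Conditions: Ac2O, pyridine, DMAP (cat.), CH2Cl2, 0 °C
Reagents that add atoms: acetic anhydride, CC(=O)OC(C)=O
Why: DMAP-catalysed acetylation installs a C11 protecting group that can later be removed by hydride, without fluoride or acid, in the presence of the silyl dienol ether.

Step 11
Reactants: 16 (2E)-3-methyl-5-[(4R,5S)-2,2,5-trimethyl-5-(prop-2-en-1-yl)-1,3-dioxan-4-yl]pent-2-en-1-yl acetate; 17 crotonaldehyde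
Product: 18 (2E)-3-methyl-5-{(4R,5S)-2,2,5-trimethyl-5-[(2E)-4-oxobut-2-en-1-yl]-1,3-dioxan-4-yl}pent-2-en-1-yl acetate
Conditions: 17 (5 equiv), second-generation Hoveyda–Grubbs catalyst RuCl2(H2IMes)(=CH-C6H4-2-OiPr) (5 mol %), CH2Cl2, 40 °C
Reagents that add atoms: none
Why: Olefin cross-metathesis of the monosubstituted allyl alkene with crotonaldehyde should give the E enal (C7 and C8 added), the trisubstituted allylic acetate alkene being inert to the catalyst.

Step 12
Reactants: 18 (2E)-3-methyl-5-{(4R,5S)-2,2,5-trimethyl-5-[(2E)-4-oxobut-2-en-1-yl]-1,3-dioxan-4-yl}pent-2-en-1-yl acetate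
Product: 19 (2E)-5-{(4R,5S)-5-[(1E,3E)-4-[(tert-butyldimethylsilyl)oxy]buta-1,3-dien-1-yl]-2,2,5-trimethyl-1,3-dioxan-4-yl}-3-methylpent-2-en-1-yl acetate
Conditions: TBSOTf (1.3 equiv), Et3N (3 equiv), CH2Cl2, −78 → 0 °C
Reagents that add atoms: tert-butyldimethylsilyl trifluoromethanesulfonate, CC(C)(C)[Si](C)(C)OS(=O)(=O)C(F)(F)F
Why: Soft vinylogous enolisation (O-silylation of the enal, then γ-deprotonation at C5 by Et3N) should give the (1E,3E)-1-siloxydiene, the E enol ether arising from the s-trans oxocarbenium ion and the E C5=C6 bond from the bulk of quaternary C4, while the cold amine-buffered medium spares the acetonide.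

Step 13
Reactants: 19 (2E)-5-{(4R,5S)-5-[(1E,3E)-4-[(tert-butyldimethylsilyl)oxy]buta-1,3-dien-1-yl]-2,2,5-trimethyl-1,3-dioxan-4-yl}-3-methylpent-2-en-1-yl acetate
Product: 20 (2E)-5-{(4R,5S)-5-[(1E,3E)-4-[(tert-butyldimethylsilyl)oxy]buta-1,3-dien-1-yl]-2,2,5-trimethyl-1,3-dioxan-4-yl}-3-methylpent-2-en-1-ol
Conditions: i-Bu2AlH (2.2 equiv), CH2Cl2, −78 °C
Reagents that add atoms: none
Why: Reductive cleavage of the acetate by the aluminium hydride at −78 °C should free the C11 alcohol under conditions that silyl enol ethers and acetonides tolerate.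

Step 14
Reactants: 20 (2E)-5-{(4R,5S)-5-[(1E,3E)-4-[(tert-butyldimethylsilyl)oxy]buta-1,3-dien-1-yl]-2,2,5-trimethyl-1,3-dioxan-4-yl}-3-methylpent-2-en-1-ol
Product: 21 (2E)-5-{(4R,5S)-5-[(1E,3E)-4-[(tert-butyldimethylsilyl)oxy]buta-1,3-dien-1-yl]-2,2,5-trimethyl-1,3-dioxan-4-yl}-3-methylpent-2-enal
Conditions: activated MnO2 (15 equiv), CH2Cl2, rt
Reagents that add atoms: none
Why: MnO2 oxidises allylic alcohols selectively under neutral conditions, so the E enal should form without isomerisation and without harm to the acid-sensitive silyl dienol ether.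

Step 15
Reactants: 21 (2E)-5-{(4R,5S)-5-[(1E,3E)-4-[(tert-butyldimethylsilyl)oxy]buta-1,3-dien-1-yl]-2,2,5-trimethyl-1,3-dioxan-4-yl}-3-methylpent-2-enal
Product: 22 (3R,4S,5S,8R,9S,10R)-8-[(tert-butyldimethylsilyl)oxy]-3,18-(isopropylidenedioxy)-12,13,14,15,16,17-hexanorlabd-6-en-11-al
Conditions: Me2AlCl (2.0 equiv), CH2Cl2, −78 → −30 °C; aqueous work-up
Reagents that add atoms: none
Why: Me2AlCl binds the formyl oxygen and lowers the LUMO of the (E)-3-methyl enal, which should add across the (1E,3E)-1-siloxydiene in a concerted, asynchronous [4+2] cycloaddition in which C5 bonds to the β-carbon C10 and the siloxy-bearing C8 to the α-carbon C9, so tether and ortho rule agree. The closest known reaction type is the Lewis-acid-promoted type 1 intramolecular Diels–Alder reaction of 1,7,9-decatrienes with a terminal formyl activator, which gives trans-decalins; this is its demanding variant with a β,β-disubstituted dienophile and an electron-rich silyl dienol ether. Ring B closes as the new cyclohexene by formation of both σ bonds (C5–C10 and C8–C9), and ring A closes through the C5–C10 bond as a six-membered ring whose four-carbon tether C1–C4 sits in a chair. C5 and C10 arise trans-fused from the transition state with the tether exo and the formyl group endo, and their absolute sense follows from C3 and C4, because the trans-fused acetonide allows only the chair with O3 and C18 equatorial and the C19 methyl axial; C9 follows from suprafacial addition to the E enal (C11 cis to C20), and C8 from the E enol ether geometry plus endo approach (silyloxy cis to formyl, erased later). The step needs endo/exo and diene-face selectivity: the first should come from the Lewis-acid-enhanced endo preference of the formyl group, the second from the acetonide lock. Me2AlCl also scavenges adventitious acid, which protects the silyl dienol ether, and the low temperature avoids E/Z scrambling of the enal.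

Step 16
Reactants: 22 (3R,4S,5S,8R,9S,10R)-8-[(tert-butyldimethylsilyl)oxy]-3,18-(isopropylidenedioxy)-12,13,14,15,16,17-hexanorlabd-6-en-11-al
Product: 23 (3R,4S,5S,8R,9S,10R,11E)-8-[(tert-butyldimethylsilyl)oxy]-3,18-(isopropylidenedioxy)-14,15,17-trinorlabda-6,11-dien-13-one
Conditions: Ph3P=CHC(O)CH3 (3 equiv), toluene, 80 °C
Reagents that add atoms: 1-(triphenylphosphoranylidene)propan-2-one, CC(=O)C=P(c1ccccc1)(c1ccccc1)c1ccccc1
Why: Wittig reaction with the stabilised acetonylidene ylide under neutral conditions should give the E enone (C12, C13 and C16 added) without epimerising C9 or eliminating the β-silyloxy group.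

Step 17
Reactants: 23 (3R,4S,5S,8R,9S,10R,11E)-8-[(tert-butyldimethylsilyl)oxy]-3,18-(isopropylidenedioxy)-14,15,17-trinorlabda-6,11-dien-13-one
Product: 24 (3R,4S,5S,8R,9S,10R)-8-[(tert-butyldimethylsilyl)oxy]-3,18-(isopropylidenedioxy)-14,15,17-trinorlabdan-13-one
Conditions: H2 (1 atm), Pd/C (10 %), EtOAc, rt
Reagents that add atoms: none
Why: Heterogeneous catalytic hydrogenation should saturate both disubstituted alkenes (C6=C7 and C11=C12) without creating a stereocentre, leaving the ketone, silyl ether and acetonide unaffected.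

Step 18
Reactants: 24 (3R,4S,5S,8R,9S,10R)-8-[(tert-butyldimethylsilyl)oxy]-3,18-(isopropylidenedioxy)-14,15,17-trinorlabdan-13-one
Product: 25 ethyl (3R,4S,5S,8R,9S,10R,13E)-8-[(tert-butyldimethylsilyl)oxy]-3,18-(isopropylidenedioxy)-17-norlabd-13-en-15-oate
Conditions: (EtO)2P(O)CH2CO2Et, NaH, THF, 0 → 50 °C
Reagents that add atoms: triethyl phosphonoacetate, CCOC(=O)CP(=O)(OCC)OCC
Why: Horner–Wadsworth–Emmons olefination of the only ketone present (C8 is still masked) should favour the E trisubstituted enoate (C14 and C15 added), the minor Z isomer being removable by chromatography.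

Step 19
Reactants: 25 ethyl (3R,4S,5S,8R,9S,10R,13E)-8-[(tert-butyldimethylsilyl)oxy]-3,18-(isopropylidenedioxy)-17-norlabd-13-en-15-oate
Product: 26 ethyl (3R,4S,5S,8R,9S,10R,13E)-8-hydroxy-3,18-(isopropylidenedioxy)-17-norlabd-13-en-15-oate
Conditions: Bu4NF, THF, 50 °C
Reagents that add atoms: none
Why: Fluoride-mediated cleavage of the hindered axial secondary silyl ether (hence the warming) should unmask the C8 alcohol while acetonide and enoate remain.

Step 20
Reactants: 26 ethyl (3R,4S,5S,8R,9S,10R,13E)-8-hydroxy-3,18-(isopropylidenedioxy)-17-norlabd-13-en-15-oate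
Product: 27 ethyl (3R,4S,5S,9S,10R,13E)-3,18-(isopropylidenedioxy)-8-oxo-17-norlabd-13-en-15-oate
Conditions: Dess–Martin periodinane, pyridine, CH2Cl2, 0 °C → rt
Reagents that add atoms: none
Why: Dess–Martin oxidation of the secondary alcohol should give the C8 ketone under mild buffered conditions, erasing the C8 stereocentre, with the C9 side chain already in the favoured equatorial position.

Step 21
Reactants: 27 ethyl (3R,4S,5S,9S,10R,13E)-3,18-(isopropylidenedioxy)-8-oxo-17-norlabd-13-en-15-oate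
Product: 28 ethyl (3R,4S,5S,9R,10S,13E)-3,18-(isopropylidenedioxy)labda-8(17),13-dien-15-oate
Conditions: Ph3PCH3Br, KOtBu, toluene, rt → 60 °C
Reagents that add atoms: methyltriphenylphosphonium bromide, C[P+](c1ccccc1)(c1ccccc1)c1ccccc1.[Br-]
Why: Wittig methylenation of the 8-ketone, a familiar operation in the labdane series, should install the exocyclic C8=C17 alkene; any base-induced equilibration at C9 converges on the equatorial side chain and the ylide does not attack the conjugated ester.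

Step 22
Reactants: 28 ethyl (3R,4S,5S,9R,10S,13E)-3,18-(isopropylidenedioxy)labda-8(17),13-dien-15-oate
Product: 29 (3R,4S,5S,9R,10S,13E)-3,18-(isopropylidenedioxy)labda-8(17),13-dien-15-ol
Conditions: i-Bu2AlH (2.5 equiv), CH2Cl2, −78 °C
Reagents that add atoms: none
Why: 1,2-Reduction of the α,β-unsaturated ester by the aluminium hydride should give the E allylic alcohol (C15) with no effect on the two alkenes or the acetonide.

Step 23
Reactants: 29 (3R,4S,5S,9R,10S,13E)-3,18-(isopropylidenedioxy)labda-8(17),13-dien-15-ol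
Product: 30 (3R,4S,5S,9R,10S,13E)-labda-8(17),13-diene-3,15,18-triol
Conditions: PPTS (0.2 equiv), MeOH, 40 °C
Reagents that add atoms: none
Why: Mild acid-catalysed transacetalisation in methanol should remove the strained six-membered acetonide without isomerising the exocyclic alkene or ionising the allylic alcohol.

Step 24
Reactants: 30 (3R,4S,5S,9R,10S,13E)-labda-8(17),13-diene-3,15,18-triol
Product: 31 (3R,4S,5S,9R,10S,13E)-15,18-bis[(tert-butyldimethylsilyl)oxy]labda-8(17),13-dien-3-ol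
Conditions: TBSCl (2.3 equiv), imidazole, CH2Cl2, 0 °C
Reagents that add atoms: tert-butyl(chloro)dimethylsilane, CC(C)(C)[Si](C)(C)Cl
Why: Sterically governed silylation: the two primary alcohols (allylic C15, neopentyl C18) should react well before the secondary C3 hydroxyl flanked by quaternary C4, leaving only C3–OH free.

Step 25
Reactants: 31 (3R,4S,5S,9R,10S,13E)-15,18-bis[(tert-butyldimethylsilyl)oxy]labda-8(17),13-dien-3-ol; 32 angelic acid
Product: 34 (3R,4S,5S,9R,10S,13E)-15,18-bis[(tert-butyldimethylsilyl)oxy]labda-8(17),13-dien-3-yl (2Z)-2-methylbut-2-enoate, via mixed anhydride 33 (not isolated)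
Conditions: 32, 2,4,6-trichlorobenzoyl chloride, Et3N, toluene, rt; then 31, toluene, 80 °C
Reagents that add atoms: none
Why: Yamaguchi-type esterification through the mixed 2,4,6-trichlorobenzoic anhydride, run without DMAP, is the established way to acylate hindered alcohols with angelic acid while keeping the Z geometry, and should give the C3 angelate.

Step 26
Reactants: 34 (3R,4S,5S,9R,10S,13E)-15,18-bis[(tert-butyldimethylsilyl)oxy]labda-8(17),13-dien-3-yl (2Z)-2-methylbut-2-enoate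
Product: 35 (3R,4S,5S,9R,10S,13E)-15,18-dihydroxylabda-8(17),13-dien-3-yl (2Z)-2-methylbut-2-enoate
Conditions: HF·pyridine, pyridine, THF, 0 °C → rt
Reagents that add atoms: none
Why: Buffered HF·pyridine should cleave both primary silyl ethers, the mildly acidic medium avoiding the base-induced 1,3-acyl shift from O3 to O18 and leaving the exocyclic alkene and the angelate untouched.

**Compound list**
1 | (2E)-4-chloro-3-methylbut-2-en-1-yl acetate | CC(=O)OC/C=C(\C)CCl | starting material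
2 | (2E)-4-chloro-3-methylbut-2-en-1-ol | OC/C=C(\C)CCl | intermediate
3 | tert-butyl{[(2E)-4-chloro-3-methylbut-2-en-1-yl]oxy}diphenylsilane | CC(C)(C)[Si](c1ccccc1)(c1ccccc1)OC/C=C(\C)CCl | intermediate
4 | methyl acetoacetate | CC(=O)CC(=O)OC | starting material
5 | dilithium dianion of methyl acetoacetate | [Li+].[Li+].[CH2-]C(=O)[CH-]C(=O)OC | intermediate
6 | methyl (6E)-8-[(tert-butyldiphenylsilyl)oxy]-6-methyl-3-oxooct-6-enoate | CC(C)(C)[Si](c1ccccc1)(c1ccccc1)OC/C=C(\C)CCC(=O)CC(=O)OC | intermediate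
7 | methyl (3R,6E)-8-[(tert-butyldiphenylsilyl)oxy]-3-hydroxy-6-methyloct-6-enoate | CC(C)(C)[Si](c1ccccc1)(c1ccccc1)OC/C=C(\C)CC[C@@H](O)CC(=O)OC | intermediate
8 | dilithium chelated alkoxide–enolate of 7 | [Li+].[Li+].CC(C)(C)[Si](c1ccccc1)(c1ccccc1)OC/C=C(\C)CC[C@@H]([O-])/C=C(\[O-])OC | intermediate
9 | methyl (2R,3R,6E)-8-[(tert-butyldiphenylsilyl)oxy]-3-hydroxy-2,6-dimethyloct-6-enoate | CC(C)(C)[Si](c1ccccc1)(c1ccccc1)OC/C=C(\C)CC[C@@H](O)[C@H](C(=O)OC)C | intermediate
10 | allyl bromide | C=CCBr | starting material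
11 | dilithium chelated alkoxide–enolate of 9 | [Li+].[Li+].CC(C)(C)[Si](c1ccccc1)(c1ccccc1)OC/C=C(\C)CC[C@@H]([O-])/C(C)=C(\[O-])OC | intermediate
12 | methyl (2R,3R,6E)-8-[(tert-butyldiphenylsilyl)oxy]-3-hydroxy-2,6-dimethyl-2-(prop-2-en-1-yl)oct-6-enoate | CC(C)(C)[Si](c1ccccc1)(c1ccccc1)OC/C=C(\C)CC[C@@H](O)[C@@](C(=O)OC)(C)CC=C | intermediate
13 | (2S,3R,6E)-8-[(tert-butyldiphenylsilyl)oxy]-2,6-dimethyl-2-(prop-2-en-1-yl)oct-6-ene-1,3-diol | CC(C)(C)[Si](c1ccccc1)(c1ccccc1)OC/C=C(\C)CC[C@@H](O)[C@@](CO)(C)CC=C | intermediate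
14 | tert-butyl({(2E)-3-methyl-5-[(4R,5S)-2,2,5-trimethyl-5-(prop-2-en-1-yl)-1,3-dioxan-4-yl]pent-2-en-1-yl}oxy)diphenylsilane | CC(C)(C)[Si](c1ccccc1)(c1ccccc1)OC/C=C(\C)CC[C@@H](OC(C)(C)OC1)[C@@]1(C)CC=C | intermediate
15 | (2E)-3-methyl-5-[(4R,5S)-2,2,5-trimethyl-5-(prop-2-en-1-yl)-1,3-dioxan-4-yl]pent-2-en-1-ol | OC/C=C(\C)CC[C@@H](OC(C)(C)OC1)[C@@]1(C)CC=C | intermediate
16 | (2E)-3-methyl-5-[(4R,5S)-2,2,5-trimethyl-5-(prop-2-en-1-yl)-1,3-dioxan-4-yl]pent-2-en-1-yl acetate | CC(=O)OC/C=C(\C)CC[C@@H](OC(C)(C)OC1)[C@@]1(C)CC=C | intermediate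
17 | crotonaldehyde, (2E)-but-2-enal | C/C=C/C=O | starting material
18 | (2E)-3-methyl-5-{(4R,5S)-2,2,5-trimethyl-5-[(2E)-4-oxobut-2-en-1-yl]-1,3-dioxan-4-yl}pent-2-en-1-yl acetate | CC(=O)OC/C=C(\C)CC[C@@H](OC(C)(C)OC1)[C@@]1(C)C/C=C/C=O | intermediate
19 | (2E)-5-{(4R,5S)-5-[(1E,3E)-4-[(tert-butyldimethylsilyl)oxy]buta-1,3-dien-1-yl]-2,2,5-trimethyl-1,3-dioxan-4-yl}-3-methylpent-2-en-1-yl acetate | CC(=O)OC/C=C(\C)CC[C@@H](OC(C)(C)OC1)[C@@]1(C)/C=C/C=C/O[Si](C)(C)C(C)(C)C | intermediate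
20 | (2E)-5-{(4R,5S)-5-[(1E,3E)-4-[(tert-butyldimethylsilyl)oxy]buta-1,3-dien-1-yl]-2,2,5-trimethyl-1,3-dioxan-4-yl}-3-methylpent-2-en-1-ol | OC/C=C(\C)CC[C@@H](OC(C)(C)OC1)[C@@]1(C)/C=C/C=C/O[Si](C)(C)C(C)(C)C | intermediate
21 | (2E)-5-{(4R,5S)-5-[(1E,3E)-4-[(tert-butyldimethylsilyl)oxy]buta-1,3-dien-1-yl]-2,2,5-trimethyl-1,3-dioxan-4-yl}-3-methylpent-2-enal (cycloaddition precursor) | O=C/C=C(\C)CC[C@@H](OC(C)(C)OC1)[C@@]1(C)/C=C/C=C/O[Si](C)(C)C(C)(C)C | intermediate
22 | (3R,4S,5S,8R,9S,10R)-8-[(tert-butyldimethylsilyl)oxy]-3,18-(isopropylidenedioxy)-12,13,14,15,16,17-hexanorlabd-6-en-11-al (trans-decalin; silyloxy, formyl and C20 on one face) | [C@@H]1(O[Si](C)(C)C(C)(C)C)C=C[C@H]2[C@@](C)(CC[C@@H](OC(C)(C)OC3)[C@@]23C)[C@@H]1C=O | intermediate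
23 | (3R,4S,5S,8R,9S,10R,11E)-8-[(tert-butyldimethylsilyl)oxy]-3,18-(isopropylidenedioxy)-14,15,17-trinorlabda-6,11-dien-13-one | [C@@H]1(O[Si](C)(C)C(C)(C)C)C=C[C@H]2[C@@](C)(CC[C@@H](OC(C)(C)OC3)[C@@]23C)[C@@H]1/C=C/C(C)=O | intermediate
24 | (3R,4S,5S,8R,9S,10R)-8-[(tert-butyldimethylsilyl)oxy]-3,18-(isopropylidenedioxy)-14,15,17-trinorlabdan-13-one | [C@@H]1(O[Si](C)(C)C(C)(C)C)CC[C@H]2[C@@](C)(CC[C@@H](OC(C)(C)OC3)[C@@]23C)[C@@H]1CCC(C)=O | intermediate
25 | ethyl (3R,4S,5S,8R,9S,10R,13E)-8-[(tert-butyldimethylsilyl)oxy]-3,18-(isopropylidenedioxy)-17-norlabd-13-en-15-oate | [C@@H]1(O[Si](C)(C)C(C)(C)C)CC[C@H]2[C@@](C)(CC[C@@H](OC(C)(C)OC3)[C@@]23C)[C@@H]1CC/C(C)=C/C(=O)OCC | intermediate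
26 | ethyl (3R,4S,5S,8R,9S,10R,13E)-8-hydroxy-3,18-(isopropylidenedioxy)-17-norlabd-13-en-15-oate | [C@@H]1(O)CC[C@H]2[C@@](C)(CC[C@@H](OC(C)(C)OC3)[C@@]23C)[C@@H]1CC/C(C)=C/C(=O)OCC | intermediate
27 | ethyl (3R,4S,5S,9S,10R,13E)-3,18-(isopropylidenedioxy)-8-oxo-17-norlabd-13-en-15-oate | O=C1CC[C@H]2[C@@](C)(CC[C@@H](OC(C)(C)OC3)[C@@]23C)[C@@H]1CC/C(C)=C/C(=O)OCC | intermediate
28 | ethyl (3R,4S,5S,9R,10S,13E)-3,18-(isopropylidenedioxy)labda-8(17),13-dien-15-oate | C=C1CC[C@H]2[C@@](C)(CC[C@@H](OC(C)(C)OC3)[C@@]23C)[C@@H]1CC/C(C)=C/C(=O)OCC | intermediate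
29 | (3R,4S,5S,9R,10S,13E)-3,18-(isopropylidenedioxy)labda-8(17),13-dien-15-ol | C=C1CC[C@H]2[C@@](C)(CC[C@@H](OC(C)(C)OC3)[C@@]23C)[C@@H]1CC/C(C)=C/CO | intermediate
30 | (3R,4S,5S,9R,10S,13E)-labda-8(17),13-diene-3,15,18-triol | C=C1CC[C@H]2[C@@](C)(CC[C@@H](O)[C@]2(C)CO)[C@@H]1CC/C(C)=C/CO | intermediate
31 | (3R,4S,5S,9R,10S,13E)-15,18-bis[(tert-butyldimethylsilyl)oxy]labda-8(17),13-dien-3-ol | C=C1CC[C@H]2[C@@](C)(CC[C@@H](O)[C@]2(C)CO[Si](C)(C)C(C)(C)C)[C@@H]1CC/C(C)=C/CO[Si](C)(C)C(C)(C)C | intermediate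
32 | angelic acid, (2Z)-2-methylbut-2-enoic acid | C/C=C(/C)C(=O)O | starting material
33 | (2Z)-2-methylbut-2-enoic 2,4,6-trichlorobenzoic anhydride | C/C=C(/C)C(=O)OC(=O)c1c(Cl)cc(Cl)cc1Cl | intermediate
34 | (3R,4S,5S,9R,10S,13E)-15,18-bis[(tert-butyldimethylsilyl)oxy]labda-8(17),13-dien-3-yl (2Z)-2-methylbut-2-enoate | C=C1CC[C@H]2[C@@](C)(CC[C@@H](OC(=O)/C(C)=C\C)[C@]2(C)CO[Si](C)(C)C(C)(C)C)[C@@H]1CC/C(C)=C/CO[Si](C)(C)C(C)(C)C | intermediate
35 | (3R,4S,5S,9R,10S,13E)-15,18-dihydroxylabda-8(17),13-dien-3-yl (2Z)-2-methylbut-2-enoate (CNP0118197.1) | C=C1CC[C@H]2[C@@](C)(CC[C@@H](OC(=O)/C(C)=C\C)[C@]2(C)CO)[C@@H]1CC/C(C)=C/CO | target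

**Count**
Total steps: 26. Longest linear sequence: 26 steps (1 → 35); methyl acetoacetate 4 enters at step 3.

**Steps most likely to fail**

Step 15 (cycloaddition). Under the Lewis acid the silyl group may be lost or transferred, so that the dienol ether adds stepwise through its s-trans conformer, a path that cannot close ring B. Alternatively the crowded cycloaddition, which builds the C19/C20 1,3-diaxial contact, may be too slow below the temperature at which the enal isomerises. The fallback changes the C8 donor from silyl to acetyl, which cannot transfer and tolerates a stronger Lewis acid. It leaves the route at silyl ether 14. Cross-metathesis with 17 (same ruthenium catalyst) should give the TBDPS-protected enal F1. Ac2O, Et3N and DMAP should convert it into the (1E,3E)-dienyl acetate F2, any 1Z isomer being unreactive and removed later. Buffered HF·pyridine should free the C11 alcohol F3, and MnO2 should give the acetoxy trienal F4. EtAlCl2 in CH2Cl2 at −78 → −20 °C should then effect the same ring closure to the 8-acetoxy aldehyde F5. Steps 16–18 are repeated on this series: acetonylidene Wittig reaction to the enone F6, hydrogenation over Rh/Al2O3 (to avoid allylic C–O hydrogenolysis) to the ketone F7, and Horner–Wadsworth–Emmons reaction to the enoate F8. Ethanolysis of the C8 acetate with K2CO3 in EtOH returns to alcohol 26.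

Step 25 (angeloylation). Acylation of the hindered C3 hydroxyl may stall, and forcing it may isomerise the angeloyl unit from Z to E. The fallback builds the Z alkene on the substrate instead of carrying it in. From alcohol 31, coupling with 2-[bis(2,2,2-trifluoroethoxy)phosphoryl]propanoic acid (EDC, DMAP, CH2Cl2) should give the phosphonopropionate ester F9, a mixture of epimers at the phosphonate α-carbon that is of no consequence. A Z-selective Still–Gennari olefination with acetaldehyde (KN(SiMe3)2, 18-crown-6, THF, −78 °C) should then deliver angelate 34 directly.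

Step 6 (quaternary carbon). Intermolecular attack of allyl bromide on the crowded, chelated tetrasubstituted enolate may be slow, letting O-allylation or retro-aldol cleavage compete, or the facial selectivity may erode. The fallback delivers the allyl group intramolecularly by a dianionic Ireland–Claisen rearrangement. From methyl ester 9, Ti(OiPr)4-catalysed transesterification in allyl alcohol should give the allyl ester F10. LiN(i-Pr)2 (2.5 equiv) in THF, −78 °C → reflux, generates the same chelated alkoxide–enolate, whose [3,3] shift forms the C4–C5 bond on the face away from the C3 chain and gives the acid F11. LiAlH4 reduces this acid to diol 13.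

**Further compounds**
F1 | step 15 | (2E)-4-[(4R,5S)-4-{(3E)-5-[(tert-butyldiphenylsilyl)oxy]-3-methylpent-3-en-1-yl}-2,2,5-trimethyl-1,3-dioxan-5-yl]but-2-enal | CC(C)(C)[Si](c1ccccc1)(c1ccccc1)OC/C=C(\C)CC[C@@H](OC(C)(C)OC1)[C@@]1(C)C/C=C/C=O
F2 | step 15 | (1E,3E)-4-[(4R,5S)-4-{(3E)-5-[(tert-butyldiphenylsilyl)oxy]-3-methylpent-3-en-1-yl}-2,2,5-trimethyl-1,3-dioxan-5-yl]buta-1,3-dien-1-yl acetate | CC(C)(C)[Si](c1ccccc1)(c1ccccc1)OC/C=C(\C)CC[C@@H](OC(C)(C)OC1)[C@@]1(C)/C=C/C=C/OC(C)=O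
F3 | step 15 | (1E,3E)-4-{(4R,5S)-4-[(3E)-5-hydroxy-3-methylpent-3-en-1-yl]-2,2,5-trimethyl-1,3-dioxan-5-yl}buta-1,3-dien-1-yl acetate | OC/C=C(\C)CC[C@@H](OC(C)(C)OC1)[C@@]1(C)/C=C/C=C/OC(C)=O
F4 | step 15 | (1E,3E)-4-{(4R,5S)-2,2,5-trimethyl-4-[(3E)-3-methyl-5-oxopent-3-en-1-yl]-1,3-dioxan-5-yl}buta-1,3-dien-1-yl acetate | O=C/C=C(\C)CC[C@@H](OC(C)(C)OC1)[C@@]1(C)/C=C/C=C/OC(C)=O
F5 | step 15 | (3R,4S,5S,8R,9S,10R)-8-acetoxy-3,18-(isopropylidenedioxy)-12,13,14,15,16,17-hexanorlabd-6-en-11-al | [C@@H]1(OC(C)=O)C=C[C@H]2[C@@](C)(CC[C@@H](OC(C)(C)OC3)[C@@]23C)[C@@H]1C=O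
F6 | step 15 | (3R,4S,5S,8R,9S,10R,11E)-8-acetoxy-3,18-(isopropylidenedioxy)-14,15,17-trinorlabda-6,11-dien-13-one | [C@@H]1(OC(C)=O)C=C[C@H]2[C@@](C)(CC[C@@H](OC(C)(C)OC3)[C@@]23C)[C@@H]1/C=C/C(C)=O
F7 | step 15 | (3R,4S,5S,8R,9S,10R)-8-acetoxy-3,18-(isopropylidenedioxy)-14,15,17-trinorlabdan-13-one | [C@@H]1(OC(C)=O)CC[C@H]2[C@@](C)(CC[C@@H](OC(C)(C)OC3)[C@@]23C)[C@@H]1CCC(C)=O
F8 | step 15 | ethyl (3R,4S,5S,8R,9S,10R,13E)-8-acetoxy-3,18-(isopropylidenedioxy)-17-norlabd-13-en-15-oate | [C@@H]1(OC(C)=O)CC[C@H]2[C@@](C)(CC[C@@H](OC(C)(C)OC3)[C@@]23C)[C@@H]1CC/C(C)=C/C(=O)OCC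
F9 | step 25 | (3R,4S,5S,9R,10S,13E)-15,18-bis[(tert-butyldimethylsilyl)oxy]labda-8(17),13-dien-3-yl 2-[bis(2,2,2-trifluoroethoxy)phosphoryl]propanoate | C=C1CC[C@H]2[C@@](C)(CC[C@@H](OC(=O)C(C)P(=O)(OCC(F)(F)F)OCC(F)(F)F)[C@]2(C)CO[Si](C)(C)C(C)(C)C)[C@@H]1CC/C(C)=C/CO[Si](C)(C)C(C)(C)C
F10 | step 6 | prop-2-en-1-yl (2R,3R,6E)-8-[(tert-butyldiphenylsilyl)oxy]-3-hydroxy-2,6-dimethyloct-6-enoate | CC(C)(C)[Si](c1ccccc1)(c1ccccc1)OC/C=C(\C)CC[C@@H](O)[C@H](C(=O)OCC=C)C
F11 | step 6 | (2R,3R,6E)-8-[(tert-butyldiphenylsilyl)oxy]-3-hydroxy-2,6-dimethyl-2-(prop-2-en-1-yl)oct-6-enoic acid | CC(C)(C)[Si](c1ccccc1)(c1ccccc1)OC/C=C(\C)CC[C@@H](O)[C@@](C(=O)O)(C)CC=C
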